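**Retrosynthetic overview**
- The butenolide ring is formed last. The target comes from a (Z)-2-en-4-ynoic acid by Ag(I) 5-exo-dig lactonisation, which also sets the Z-benzylidene.
- The enynoic acid comes from acyl–O hydrolysis of an enyne-bearing α-alkylidene-β-lactone. The carbinol oxygen carries the acyl group temporarily, so it never needs a protecting group.
- The enyne β-lactone comes from a (Z)-α-chloroalkylidene-β-lactone and an aryl acetylene by Sonogashira coupling at the vinylogous acyl chloride.
- Key step: the chloro-β-lactone comes from an (S)-1,3-diarylpropargylic alcohol, CO and Cl by Pd(II)/CuCl2 syn chlorocarbonylation. This forms the temporary oxetanone ring first and fixes the tetrasubstituted alkene geometry.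
- The propargylic alcohol comes from the aryl aldehyde and the same aryl acetylene by catalytic asymmetric alkynylation, which sets the only stereocentre through C–C bond formation.

Assumption: CIP analysis of the given SMILES gives an (S) carbinol (O > butenolide C3 > aryl > H) and a (Z) exocyclic alkene. Compounds 1 and 4 are taken as commercial.

**Step 1**
Reactants: 1, 2-bromo-4-iodophenol
Product: 2, tert-butyl(2-bromo-4-iodophenoxy)dimethylsilane
Conditions: TBSCl, imidazole, DMF, rt
Reagents that add atoms: TBSCl, CC(C)(C)[Si](C)(C)Cl
Why: Imidazole-promoted silyl ether formation masks the acidic, oxidisable phenol for the organozinc, Cu(II) and Pd steps, and the group is later removed by the same hydroxide that opens the lactone.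

**Step 2**
Reactants: 2
Product: 3, (2-bromo-4-ethynylphenoxy)(tert-butyl)dimethylsilane
Conditions: HC≡CMgBr, ZnBr2, THF, 0 °C; then 2, Pd(PPh3)4 (4 mol %), rt
Reagents that add atoms: ethynylmagnesium bromide, C#C[Mg]Br
Why: Negishi coupling of ethynylzinc bromide at rt reacts only at C–I (the C–Br is ortho-oxygenated and electron-rich), and it gives the terminal alkyne directly without a basic C-desilylation that would strip the aryl silyl ether.

**Step 3**
Reactants: 4, 3,5-dibromo-4-hydroxybenzaldehyde
Product: 5, 3,5-dibromo-4-methoxybenzaldehyde
Conditions: MeI, K2CO3, DMF, rt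
Reagents that add atoms: iodomethane, CI
Why: Williamson etherification of the acidic 2,6-dibromophenol is fast and installs the only methyl ether of the target.

**Step 4**
Reactants: 5; 3 (2.5 equiv, excess recovered)
Product: 6, (S)-3-[3-bromo-4-(TBSO)phenyl]-1-(3,5-dibromo-4-methoxyphenyl)prop-2-yn-1-ol
Conditions: 3, Et2Zn, Cy2NH (5 mol %), (R)-BINOL (20 mol %), Et2O, rt; Ti(OiPr)4 (50 mol %); then 5, rt; aq NH4Cl
Reagents that add atoms: none
Why: In this BINOL–Ti(IV)-catalysed asymmetric alkynylzinc addition to an aromatic aldehyde with no ortho substituents (the best substrate class, about 90–95 % ee expected), the (S)-ligand attacks the Si face to give (R)-carbinols, so (R)-BINOL attacks the Re face and gives (S) (O > alkynyl > aryl > H), to be confirmed by Mosher ester analysis.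

**Step 5 (key step)**
Reactants: 6
Product: 7, (S,Z)-3-{[3-bromo-4-(TBSO)phenyl](chloro)methylidene}-4-(3,5-dibromo-4-methoxyphenyl)oxetan-2-one
Conditions: PdCl2 (10 mol %), CuCl2 (5 equiv), 2,6-di-tert-butylpyridine (1.5 equiv), CO (20 atm), THF, 30 °C
Reagents that add atoms: carbon monoxide, [C-]#[O+]; copper(II) chloride (Cl source and reoxidant), Cl[Cu]Cl
Why: In this Pd(II)/CuCl2 chlorocarbonylative cyclisation of a 2-alkynol (a known reaction type, extended here to a 1,3-diaryl substrate), hydroxyl-anchored syn addition puts C=O on the proximal alkyne carbon and Cl on the benzylic distal carbon on the same side (Z), the carbinol C–O bond is never broken so (S) is retained, ionisation or Meyer–Schuster rearrangement is disfavoured by the electron-poor dibromoaryl ring and the proton scavenger, and the Pd(II)-only manifold leaves the Ar–Br bonds untouched.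

**Step 6**
Reactants: 7; 3 (1.3 equiv)
Product: 8, (S,Z)-3-{1,3-bis[3-bromo-4-(TBSO)phenyl]prop-2-yn-1-ylidene}-4-(3,5-dibromo-4-methoxyphenyl)oxetan-2-one
Conditions: Pd(PPh3)4 (5 mol %), CuI (10 mol %), iPr2NEt, MeCN/THF, 30 °C, Ar
Reagents that add atoms: none
Why: Stereoretentive Sonogashira coupling works because the C–Cl bond is a strained vinylogous acyl chloride that adds to Pd(0) near rt while electron-rich ortho-oxygenated Ar–Br bonds need heating, and the ring C4–O bond lies in the nodal plane of the exocyclic π bond so π-allyl ionisation cannot racemise the centre.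

**Step 7**
Reactants: 8
Product: 9, (Z)-3,5-bis(3-bromo-4-hydroxyphenyl)-2-[(S)-(3,5-dibromo-4-methoxyphenyl)(hydroxy)methyl]pent-2-en-4-ynoic acid
Conditions: LiOH (8 equiv), THF/H2O 3:1, 0 °C to rt; then 10 % citric acid to pH 3–4
Reagents that add atoms: lithium hydroxide/water, [Li+].[OH-] and O
Why: BAc2 saponification opens the strained β-lactone by acyl–O cleavage, which retains the benzylic C–O bond and the (S) centre, while hydroxide also removes both labile aryl TBS ethers and leaves the aryl methyl ether, the Ar–Br bonds and the alkene geometry (CO2H cis to alkynyl) unchanged.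

**Step 8**
Reactants: 9
Product: 10, target, (Z)-5-(3-bromo-4-hydroxybenzylidene)-4-(3-bromo-4-hydroxyphenyl)-3-[(S)-(3,5-dibromo-4-methoxyphenyl)(hydroxy)methyl]furan-2(5H)-one
Conditions: AgNO3 (10 mol %), acetone, rt, dark
Reagents that add atoms: none
Why: Ag(I)-catalysed 5-exo-dig cycloisomerisation of a (Z)-2-en-4-ynoic acid proceeds by anti oxy-metalation and protodemetalation, which places the aryl group cis to the ring oxygen (Z), under neutral conditions that never form a dienolate, so the carbinol cannot eliminate or racemise, and its OH is trans to the alkyne and cannot compete.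

**Compound list**
1 | 2-bromo-4-iodophenol | Oc1ccc(I)cc1Br | starting material
2 | tert-butyl(2-bromo-4-iodophenoxy)dimethylsilane | CC(C)(C)[Si](C)(C)Oc1ccc(I)cc1Br | intermediate
3 | (2-bromo-4-ethynylphenoxy)(tert-butyl)dimethylsilane | C#Cc1ccc(O[Si](C)(C)C(C)(C)C)c(Br)c1 | intermediate (used twice)
4 | 3,5-dibromo-4-hydroxybenzaldehyde | O=Cc1cc(Br)c(O)c(Br)c1 | starting material
5 | 3,5-dibromo-4-methoxybenzaldehyde | COc1c(Br)cc(C=O)cc1Br | intermediate
6 | (S)-1,3-diarylpropargylic alcohol | COc1c(Br)cc([C@H](O)C#Cc2ccc(O[Si](C)(C)C(C)(C)C)c(Br)c2)cc1Br | intermediate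
7 | (S,Z)-α-chloroalkylidene-β-lactone | COc1c(Br)cc([C@@H]2OC(=O)/C2=C(\Cl)c3ccc(O[Si](C)(C)C(C)(C)C)c(Br)c3)cc1Br | intermediate
8 | (S,Z)-enyne β-lactone | COc1c(Br)cc([C@@H]2OC(=O)/C2=C(\C#Cc3ccc(O[Si](C)(C)C(C)(C)C)c(Br)c3)c3ccc(O[Si](C)(C)C(C)(C)C)c(Br)c3)cc1Br | intermediate
9 | (S,Z)-hydroxy enynoic acid | COc1c(Br)cc([C@H](O)/C(C(=O)O)=C(/C#Cc2ccc(O)c(Br)c2)c2ccc(O)c(Br)c2)cc1Br | intermediate
10 | CID71459453 | COc1c(Br)cc([C@H](O)C2=C(c3ccc(O)c(Br)c3)/C(=C/c3ccc(O)c(Br)c3)OC2=O)cc1Br | target

**Total steps:** 8. **Longest linear sequence:** 7 (steps 1, 2, 4, 5, 6, 7, 8).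

**Steps most likely to fail, with fallbacks**
1. **Step 5.** The 1,3-diaryl substrate is outside the proven scope. Possible failures are trans-chloropalladation giving the useless E-chloride, oxidation to the ynone, Meyer–Schuster rearrangement, and chloride opening of the benzylic lactone.
   - Fallback: drop the β-lactone relay and form the C3–carbinol bond last.
   - Convert 3 to the arylpropiolic acid (EtMgBr, CO2), then add I2 to give the (E)-2,3-diiodoacrylic acid.
   - A β-selective Sonogashira/lactonisation with 3 then gives the 3-iodo-(Z)-ylidenebutenolide.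
   - Finish with a catalytic asymmetric Ni/Cr (Nozaki–Hiyama–Kishi) addition to 5 and fluoride desilylation.
2. **Step 6.** The activated C–Cl must react in preference to four Ar–Br bonds at a hindered, aryl-bearing carbon.
   - Fallback: reduce the competition instead of tuning the catalyst.
   - Run steps 4–8 with the non-brominated 4-(TBSO)phenylacetylene.
   - Install the two B/C-ring bromines last by ortho-selective monobromination of the bis-phenol (2 equiv Bu4NBr3 or NBS/iPr2NH). Ring A has no free activated position, though its two Ar–Br bonds are still present during the coupling.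
3. **Step 8.** The electron-rich aryl alkyne may favour 6-endo closure to the 2-pyranone.
   - Fallback: change how the ring is closed. Couple 7 with a 1-ethoxy-2-arylvinylstannane (Stille coupling of an acyl-anion equivalent) instead of the alkyne.
   - Hydrolysis then gives the γ-keto acid, which closes to the 5-benzyl-5-hydroxybutenolide.
   - Acid-catalysed dehydration gives the thermodynamically preferred (Z)-ylidene with no regiochemical ambiguity.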